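- An excess read in one run cannot be carried to another flask as it stands: it is a lead divided by all the product, so the same lead counts for less once more product stands beside it. I therefore followed the lead itself, left-handed product minus right-handed product.

| setting | blue | violet | south-east | north-west |
|---|---|---|---|---|
| left-handed substrate | 0.12 M | 0.50 M | 0.25 M | 0.25 M |
| right-handed substrate | 0.12 M | 0.50 M | 0.25 M | 0.25 M |
| coupling partner | 0.55 M | 0.55 M | 0.550 M | 0.550 M |
| catalyst | 0.12 mM | 0.12 mM | 0.12 mM | 0.12 mM |
| temperature | 20 °C | 38 °C | 25 °C | 50 °C |
| remark | run made earlier | run made earlier |  |  |
| time |  |  | 3.0 min | 3.0 min |

| run | time / s | left-handed product / % | right-handed product / % |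
|---|---|---|---|
| blue | 25.0 | 10.6 | 4.4 |
| blue | 50.0 | 17.2 | 10.1 |
| blue | 80.0 | 25.0 | 13.6 |
| blue | 120 | 32.0 | 18.1 |
| violet | 10.0 | 9.8 | 5.2 |
| violet | 20.0 | 16.3 | 8.0 |
| violet | 40.0 | 21.1 | 12.2 |
| violet | 60.0 | 25.0 | 15.2 |

(scatter of a reading: 0.5 percentage points)

1. the flask with the highest excess of left-handed product over right-handed product ("all alike" if they lie within 1.5 percentage points) (south-east / north-west / all alike)
2. excess of left-handed product over right-handed product at the end, south-east
3. excess of left-handed product over right-handed product at the end, north-west

- catalyst is single-handed; left-handed substrate and right-handed substrate are mirror images of each other, charged as a racemate, each of them at the stated concentration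
- steps under discussion: coupling partner + catalyst + left-handed substrate -> catalyst + left-handed product; coupling partner + catalyst + right-handed substrate -> catalyst + right-handed product; left-handed substrate <-> right-handed substrate; coupling partner -> decomposition product; 2 coupling partner -> homo dimer; left-handed product <-> right-handed product
- an excess is the difference of the two amounts in percent of their sum
- an excess is below zero if the other one leads

- From the second reading to the last, 29.8% of the new product went to the lead in the blue run, but 9.43% in the violet run, as readings with their scatter. I call this the lead share: the gain in lead over the gain in total product between two times. An excess rises while the lead share stands above it and falls while it stands below.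
- Time: by hand, more time adds product, and the lead grows by the lead share of it. South-east at 25 °C lies near the blue run in temperature, so I expected its lead still to grow, though thinned by more product. I put its excess under the blue run's last 27.7%, at about 24.4%.
- Temperature: by hand, heat that speeds both couplings alike keeps the ratio of their rate constants, so the lead share should match at equal total product, though a hotter flask reaches a given total sooner. Yet the share was lower in the hotter violet run, although that run ended its span at 40.2% of total product against 50.1% in the blue run; the two runs also differ in their charge. I read this as something taking the lead back when hot, so at 50 °C I expected a lead share near zero or below, and north-west under 5.00%.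
- The forecast named south-east, with 22% and 11%, the second above my limit, and said of the blue run that “there is no visible racemisation”.
- The simulation gave south-east, with 22.6% there and 1.06% in north-west, which is under my limit.

    coupling partner + catalyst + left-handed substrate → catalyst + left-handed product (k = 210 M⁻² s⁻¹, Ea = 40.0 kJ mol⁻¹)
    coupling partner + catalyst + right-handed substrate → catalyst + right-handed product (k = 93.0 M⁻² s⁻¹, Ea = 40.0 kJ mol⁻¹)
    left-handed substrate ⇌ right-handed substrate (k = 0.00490 s⁻¹, Ea = 82.0 kJ mol⁻¹)
    coupling partner → decomposition product (k = 1.40 × 10⁻⁶ s⁻¹, Ea = 111 kJ mol⁻¹)
    2 coupling partner → homo dimer (k = 0.00250 M⁻¹ s⁻¹, Ea = 56.0 kJ mol⁻¹)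
    left-handed product ⇌ right-handed product (k = 0.00110 s⁻¹, Ea = 90.0 kJ mol⁻¹)
    (constants at 25 °C)

- In south-east the interconversion of the two products has a relaxation half-life of 5.25 min by this step alone, longer than the 3.0 min of the flask, and its activation energy lies 50.0 kJ mol⁻¹ above that of the left-handed coupling. The lead share from 1.50 min to 3.00 min was 7.95% in south-east and −30.4% in north-west, while the south-east flask left until 5.0 min showed −8.68% over its added time and ended at an excess of 18.3%.

The data come from a simulation for substances that don't exist; scatter was added.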